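Alder's converted fraction of Z, taken as the mean of its X and Z columns, rose from 0.0285 at 8.00 min to 0.0920 at 40.0 min, and I built my reckoning on that sag.

in all of them: Z 0.25 M

| charge | D | J | remark |
|---|---|---|---|
| elm | 0.15 M | 0.70 mM | run made earlier |
| birch | 0.22 M | 0.70 mM | run made earlier |
| alder | 0.30 M | 0.35 mM | run made earlier |
| flask | 0.300 M | 0.70 mM |  |

| run | time / min | X / % | Z / % |
|---|---|---|---|
| elm | 8.00 | 2.6 | 96.1 |
| elm | 20.0 | 6.8 | 91.7 |
| elm | 40.0 | 13.7 | 87.3 |
| elm | 90.0 | 20.3 | 79.7 |
| birch | 12.0 | 6.7 | 93.9 |
| birch | 30.0 | 11.0 | 85.1 |
| birch | 60.0 | 17.9 | 80.3 |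
| birch | 90.0 | 23.0 | 77.3 |
| alder | 8.00 | 4.0 | 98.3 |
| alder | 20.0 | 4.0 | 94.8 |
| alder | 40.0 | 9.4 | 91.0 |
| alder | 90.0 | 14.2 | 88.1 |

(each reading ± 1 percentage point)

- apparent order in D when 5.0% of the Z are converted (percent change of the rate of making X for one percent more D charged)
- apparent order in J when 5.0% of the Z are converted (percent change of the rate of making X for one percent more J charged)

- steps under discussion: D + J -> Q; Z + Q <-> L; L -> E; E -> J + X; 2 D -> G

First I asked why the curves bend. Alder still held 88.1% of its Z at 90.0 min, so I looked past Z and took D to be falling on its own clock, whatever J did.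

Then I asked what that means for J. I defined the time exponent as the percent more conversion gained for one percent more time, and alder, with the D charge of this flask, gave 0.728. If J merely multiplies the curve, one percent more J reaches the same conversion sooner, by the inverse of the exponent in percent, and there the curve is steeper. So I put the order in J at that inverse, 1.37, a reckoning on scattered readings.

Last I asked what D buys. From elm to birch, D rose 1.47-fold and X at 90.0 min rose 1.13-fold. That is a scattered reading of order 0.326 in late X, not in the rate at the conversion asked, but I committed to it as my estimate in D, lower than the forecast's.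

The forecast said 1 in D and 1.4 in J, and held that “the initial rate is first order in both D and J”.

The flask gave 0.40 in D and 1.2 in J.

    D + J → Q (k = 20.2 /M/min)
    Z + Q ⇌ L (K = 7.77 /M, k = 46.8 /M/min)
    L → E (k = 16.8 /min)
    E → J + X (k = 9.71 /min)
    2 D → G (k = 0.110 /M/min)

In this flask X rose from 4.46% at 8.00 min to 16.3% at 40.0 min, a time exponent of 0.806, whose inverse, 1.24, stands beside the order of 1.2. A straight line through zero has exponent one and inverse one. The loss of 2 D to G used D 4.7 times as fast as the making of Q at the start, and in a run of this flask without that loss the order in J went from 1.2 to 1.0.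

The data are simulated for an exercise; scatter was added.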